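Remarks on the chemistry. Germacrane numbering (C1–C15) is used for every compound, including the monocyclic ones made from carvone; ring A is C3–C8 and ring B is C8, C9, C10, C1, C2, C3. The stereocentre of (S)-carvone is never touched and becomes C7; its descriptor changes between S and R along the route only because CIP priorities change. Compounds 6 and 7 are taken as purchasable. The way to the tricyclic diol and the end game were reworked in four places: the C9–C2 side chain is made Z- and regio-defined by olefination, the acid level at C12 is reached only after the enolate chemistry, the C8 hydroxyl is carried as a silyl ether through the lactonisation, and the C3 ketone is reduced under chelation control.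

## Structural features

The target is a germacranolide: a ten-membered carbocycle (C1–C10) fused at C6–C7 to an α-methylene-γ-butyrolactone (O on C6, C12 carbonyl, C11=C13 exocyclic), with H6 and H7 cis. The carbocycle carries a cis-configured trisubstituted epoxide at C1–C10 (methyl C14 on C10), a Z-trisubstituted double bond C4=C5 (methyl C15 on C4), an allylic acetate at C3 and a methacrylate at C8. There are six stereocentres, 1R,3S,6S,7R,8R,10S: C6, C7 and C8 are contiguous, C10 and C1 form the epoxide next to them, and C3 sits alone between the epoxide and the alkene. The fragile groups are the exocyclic methylene lactone (Michael acceptor, hydride-sensitive, able to isomerise into the ring), the allylic C6–O lactone bond, two different esters that rule out any late hydrolysis, and an epoxide flanked by oxygen functions. A free C8 hydroxyl can also attack the lactone carbonyl and move the lactone from O6 to O8. The real difficulty is the medium ring itself, which must hold two cis-configured units and three oxygen-bearing stereocentres that cannot be set independently of the ring conformation. The feature that the key step exploits is that the oxygenated carbons C3 and C8 lie 1,6 to each other, and that each half of the ring between them contains one cis element (Z-C4=C5 with the cis-lactone at C6–C7 on one side, the cis C9–C10–C1–C2 unit on the other). A bond from C3 to C8 therefore turns the ten-membered ring into two cis-fused cyclohexenes (ring A and ring B), a decalin-3,8-diol whose central bond is cut.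

## Logic of the disconnections

27 to 26: the C3–O acyl bond of the acetate is cut last, because the acetate would not survive any reductive or basic step and its removal leaves a simple secondary allylic alcohol. The forward step only has to acylate without opening the epoxide or exchanging the methacrylate.

26 to 25: the C3–H bond is cut, which turns the C3 carbinol into the enone carbonyl that the ring opening delivers. The gain is that C3 need not be carried as a stereocentre earlier. The demand is 1,2-selectivity in the presence of three conjugated acceptors and control of the face, which the epoxide oxygen on C1 can provide by chelation.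

25 to 24: the C8–O acyl bond of the methacrylate is cut. It is placed after the epoxidation because the free C8 hydroxyl is needed to direct it, and before the C3 reduction so that O8 is capped early. The demand is fast acylation of a hindered secondary alcohol under mild base.

24 to 23: the two C–O bonds of the epoxide (C1–O, C10–O) are cut back to the Z-C1=C10 alkene. The homoallylic C8 hydroxyl is the handle, and the C4=C5 alkene is protected by being part of an enone at this stage. The demand is delivery of oxygen to one face only.

23 to 22: the C8–H bond is cut, giving the 3,8-diketone. This removes the C8 stereocentre and reaches the direct product of a glycol fission. The demand is a hydride that takes the saturated ketone and not the enone or the exocyclic methylene, from the correct face, and quickly.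

22 to 21 (key disconnection): C3 and C8 are reconnected; in the forward sense the C3–C8 bond of a cis-diol is broken. Two carbonyl groups in a 1,6-relation are exactly what a glycol cleavage leaves behind. The gain is the largest of the plan: the ten-membered ring, both Z geometries and the cis-lactone are all stored in six- and five-membered rings. The demand is a cis-diol and an oxidant mild enough for a product that is a β-acyloxy ketone.

21 to 20: the C2–C3 bond of ring B is cut, which is the retron of an intramolecular allylation of the C3 ketone. Because C2 is tied to C8 through C9 and the Z-alkene, it can only reach the carbonyl face on which C9 stands, so the cis-diol follows from the tether. The demand is a metal that inserts into an allylic halide and tolerates a lactone, an enone and a free hydroxyl, and C–C bond formation at the halide-bearing carbon.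

20 to 19 to 18: the C2–Br bond and the silyl ethers are functional-group changes. The allylic bromide is made immediately before use because it would not survive any earlier step. The demand is that the C2 oxygen is protected by a group that outlasts all steps up to the lactone.

18 to 15: the C6–O bond of the lactone is cut. C6 is the γ-position of the ring A enone and, once C8 is quaternary, the only position that can be enolised. The gain is that the lactone becomes an acrylic acid side chain on C7. The demand is halogenation at C6 anti to that side chain, so that displacement with inversion gives the cis-fused ring.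

15 to 13 to 12: C12 is taken back from the acid to a protected allylic alcohol, because an acrylate could not be present during the two enolate steps. The demand is a pair of silyl ethers (C12 and C2) that can be told apart.

12 to 11: the C8–O bond is cut (enolate hydroxylation). It is placed after the alkylation so that oxygen enters anti to the C7 side chain at a tertiary enolate. The demand is regioselective α′-enolisation of an enone that also has γ-hydrogens.

11 to 5 and 10: the C8–C9 bond is cut, the convergent step that joins the ring A piece to the C9–C10(C14)–C1–C2 piece. The demand is a kinetic enolate and an allylic bromide that reacts at its primary carbon.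

5 to 4 to 2 to 1: the C12–O bond is cut back to the isopropenyl methyl group. This oxidation must come first, while the isopropenyl group is the only electron-rich alkene in the molecule. The demand is chlorination of the 1,1-disubstituted alkene and not of the enone.

10 to 9 to 8, then to 6 and 7: the C10=C1 double bond is cut by an olefination retron. This fixes the Z geometry that ring B needs, places the methyl group on C10 without ambiguity and delivers C9 and C2 at different oxidation levels. The demand is high Z selectivity for a trisubstituted enoate.

## Other disconnections considered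

Alternative 1: The cut is the acyl–alkenyl bond C5–C6. In the forward sense the seco thioester–alkenylstannane A1 would be cyclised with Pd2(dba)3, tri(2-furyl)phosphine and CuO2P(C6H5)2: zerovalent palladium inserts into the C–S bond with help from the copper carboxylate-type salt, the alkenyl group is transferred from tin, and reductive elimination closes the ring to the Z-enone A2.
- In its favour: the coupling is neutral and base-free, the Z geometry of C4=C5 is transferred with retention from the stannane, and C3 and C8 are set in an open chain by reagent control. On the last point it is better than the chosen plan, which has to create C3, C8 and the epoxide inside a ten-membered ring.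
- Against it here: the ten-membered ring must be closed by a bimolecular-type coupling at high dilution, in competition with oligomerisation, and a strained palladacycle has to eliminate. A2 also has an epimerisable C7 between a ketone and an ester.
- The lactone then still needs a face-selective C6 reduction to the cis isomer, the exocyclic methylene has to be added to the lactone enolate late, and the epoxide is still missing.
- On structure, the chosen plan gets the Z-alkenes and the cis-lactone for nothing, and A1 must build two Z-trisubstituted alkenes separately. On mechanism, the fragmentation has no ring-closure entropy to pay and the coupling does. On step economy the two are about equal at best, because A1 needs several stereodefined fragments and three protecting groups.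

Alternative 2: The cut is the C1=C10 double bond. In the forward sense the eleven-membered α-chlorosulfone A3 would be treated with KOC(CH3)3; deprotonation on the far side of sulfur gives the episulfone, which loses SO2 and contracts to the ten-membered diene lactone A4.
- In its favour: the ring is first closed as an eleven-membered sulfide, which is easier than a direct ten-membered C–C closure; SO2 loss is irreversible; and C3, C6, C7 and C8 pass through ring formation unchanged. On preserving C3 and C8 it is better than the chosen plan, which erases and resets them.
- Against it here: the new alkene is trisubstituted, so one α-carbon of the sulfone is tertiary and both chlorination and deprotonation there are hindered. The strong base meets a lactone with enolisable C11 hydrogens and an allylic C6–O bond that can eliminate. The alkene geometry is not fixed by the ten-membered ring, and strong bases tend towards E alkenes in this contraction.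
- On structure, the chosen plan takes the Z geometry of C1=C10 from a cyclohexene and is better there. On mechanism, both are fragmentations that avoid a true macrocyclisation and are equal in that respect. On step economy A4 still needs the lactone methylenation, two deprotections, epoxidation and both acylations, so it is not shorter.

Alternative 3: The cut is the C4=C5 double bond. In the forward sense the xylose-derived lactol phosphonate A5 would be treated with K2CO3 and 18-crown-6; the bis(trifluoroethyl) β-ketophosphonate is deprotonated at C4, the small amount of open hydroxy-aldehyde is trapped, and the olefination closes the ring to the Z-enone A6 while releasing the C8 hydroxyl.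
- In its favour: the sugar supplies the oxygenated C6 and C8 and the C7 branch point in defined form, the base is mild, and the kinetic Z preference of the trifluoroethyl phosphonate matches the target. A6 already has the hydroxy-enone pattern of 23, so no chemoselective reduction of a diketone and no guess about the face at C8 are needed. That is a real advantage over the chosen plan.
- Against it here: a ten-membered ring with a trisubstituted Z-enone has to form by olefination from a lactol that is mostly closed, so intermolecular reaction competes. The skipped C1=C10 alkene can move into conjugation with the ketophosphonate under base. The released C8 alkoxide can add across the ring or take over the lactone. The exocyclic methylene must be introduced late next to a ketone.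
- On structure, both plans draw C6–C8 from the chiral pool and are equal in that respect. On mechanism, the chosen plan avoids ring closure altogether. On step economy, the protecting-group work on a pentose usually costs more steps than the carvone sequence.

Key step: step 15

Step 1
Reactants: 1 (S)-(+)-carvone
Product: 2 (5S)-5-(3-chloroprop-1-en-2-yl)-2-methylcyclohex-2-en-1-one (10-chlorocarvone; chlorine on C12)
Conditions: Ca(OCl)2, CO2 (dry ice), CH2Cl2/H2O, 0 °C
Reagents that add atoms: calcium hypochlorite, [Ca+2].[O-]Cl.[O-]Cl
Why: Ene-type allylic chlorination by hypochlorous acid formed in the flask; the electron-rich 1,1-disubstituted isopropenyl alkene reacts and the enone alkene does not, and C7 is not involved.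

Step 2
Reactants: 2 10-chlorocarvone
Product: 4 (5S)-5-(3-hydroxyprop-1-en-2-yl)-2-methylcyclohex-2-en-1-one (10-hydroxycarvone), via 10-acetoxycarvone 3 (not isolated)
Conditions: KOAc, 18-crown-6 (cat.), DMF, 60 °C; then K2CO3 (cat.), MeOH, 0 °C to rt
Reagents that add atoms: potassium acetate, CC(=O)[O-].[K+]
Why: SN2 displacement of the primary allylic chloride by acetate (the allyl-shifted pathway would give the same product), then base-catalysed transesterification of the acetate to methanol; the mild base leaves the enone and C7 alone.

Step 3
Reactants: 4 10-hydroxycarvone
Product: 5 (5S)-5-[3-(tert-butyldimethylsilyloxy)prop-1-en-2-yl]-2-methylcyclohex-2-en-1-one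
Conditions: TBSCl, imidazole, CH2Cl2, rt
Reagents that add atoms: tert-butyldimethylsilyl chloride, CC(C)(C)[Si](C)(C)Cl
Why: Standard silylation of a primary allylic alcohol; the ether masks C12–OH during the two enolate steps and can later be removed in the presence of the bulkier silyl ether on C2.

Step 4
Reactants: 6 2-[(tert-butyldiphenylsilyl)oxy]acetaldehyde; 7 ethyl 2-[bis(2,2,2-trifluoroethoxy)phosphoryl]propanoate
Product: 8 ethyl (Z)-4-[(tert-butyldiphenylsilyl)oxy]-2-methylbut-2-enoate
Conditions: KN(SiMe3)2, 18-crown-6, THF, −78 °C
Reagents that add atoms: none
Why: Still–Gennari olefination: the electron-poor phosphonate eliminates fast from the kinetic adduct and gives the Z-trisubstituted enoate. This puts the methyl group on the future C10 and leaves C9 (ester) and C2 (silyl ether) differentiated.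

Step 5
Reactants: 8 Z-enoate
Product: 9 (Z)-4-[(tert-butyldiphenylsilyl)oxy]-2-methylbut-2-en-1-ol
Conditions: iBu2AlH, CH2Cl2, −78 °C
Reagents that add atoms: none
Why: 1,2-Reduction of the conjugated ester to the allylic alcohol by the aluminium hydride; the alkene geometry and the silyl ether are not affected.

Step 6
Reactants: 9 Z-allylic alcohol
Product: 10 [(Z)-4-bromo-3-methylbut-2-enoxy](tert-butyl)diphenylsilane
Conditions: CBr4, PPh3, CH2Cl2, 0 °C
Reagents that add atoms: carbon tetrabromide, BrC(Br)(Br)Br
Why: Appel reaction; the oxyphosphonium ion is displaced by bromide at the primary carbon under neutral conditions, without allylic shift or Z/E isomerisation.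

Step 7
Reactants: 5 silyl ether of 10-hydroxycarvone; 10 Z-allylic bromide
Product: 11 (7S,8R)-ketone: (5S,6R)-6-[(Z)-4-(tert-butyldiphenylsilyloxy)-2-methylbut-2-enyl]-5-[3-(tert-butyldimethylsilyloxy)prop-1-en-2-yl]-2-methylcyclohex-2-en-1-one
Conditions: LiN(iPr)2, THF, −78 °C; then 10, DMPU, −78 to −30 °C
Reagents that add atoms: none
Why: Alkylation of the kinetic α′-enolate (C8) of the enone with a reactive 2-substituted allylic bromide forms C8–C9. The electrophile enters anti to the C7 side chain; this C8 configuration is erased again in step 8.

Step 8
Reactants: 11 alkylated ketone
Product: 12 (7R,8R)-8-hydroxy ketone (hydroxyl trans to the C7 side chain and C9 cis to it)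
Conditions: KN(SiMe3)2, THF, −78 °C; then 2-(phenylsulfonyl)-3-phenyloxaziridine, −78 °C
Reagents that add atoms: 2-(phenylsulfonyl)-3-phenyloxaziridine, O=S(=O)(c1ccccc1)N1OC1c1ccccc1
Why: Davis oxidation of the tetrasubstituted potassium enolate. Allylic strain turns the C7 side chain pseudo-axial, so oxygen is delivered to the opposite face; C8 is now quaternary and only C6 can be enolised afterwards.

Step 9
Reactants: 12 hydroxy ketone
Product: 13 (7R,8R)-12-alcohol (primary allylic alcohol on the C7 side chain; silyl ether on C2 retained)
Conditions: PPTS (cat.), MeOH, rt
Reagents that add atoms: none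
Why: Acid-catalysed methanolysis removes the primary tert-butyldimethylsilyl ether far faster than the tert-butyldiphenylsilyl ether; the tertiary ketol is inert.

Step 10
Reactants: 13 12-alcohol
Product: 15 (7R,8R)-acrylic acid (C12 carboxylic acid on C11=C13), via enal 14 (not isolated)
Conditions: TEMPO (cat.), PhI(OAc)2, CH2Cl2, rt; then NaClO2, NaH2PO4, 2-methyl-2-butene, t-BuOH/H2O, 0 °C
Reagents that add atoms: sodium chlorite, [Na+].[O-]Cl=O
Why: Oxoammonium oxidation takes only the primary allylic alcohol (the tertiary ketol cannot be oxidised); Pinnick oxidation then converts the enal to the acid while the alkene scavenger removes hypochlorite.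

Step 11
Reactants: 15 acrylic acid
Product: 18 (6S,7S,8R)-cis-lactone enone with trimethylsilyl ether on O8 and tert-butyldiphenylsilyl ether on C2, via tris-silylated dienol ether 16 (not isolated), via C6 bromide 17 (not isolated)
Conditions: TMSOTf, Et3N, CH2Cl2, 0 °C; then NBS, THF, −78 °C; then aq. NaHCO3, rt
Reagents that add atoms: trimethylsilyl triflate, C[Si](C)(C)OS(=O)(=O)C(F)(F)F
Why: Soft enolisation can only remove a C6 hydrogen, giving the silyloxy diene (acid and C8 hydroxyl are silylated too). NBS brominates the diene terminus C6 anti to the C7 side chain (vinylogous α-bromination of a silyl dienol ether). Bicarbonate then frees the carboxylate, which displaces the allylic bromide from the rear (5-exo SN2), so O6 ends cis to C11 and C6 becomes S.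

Step 12
Reactants: 18 silylated lactone enone
Product: 19 (6S,7S,8R)-lactone enone diol (free C8 hydroxyl and free allylic C2 hydroxyl)
Conditions: HF·pyridine, pyridine, THF, 0 °C to rt
Reagents that add atoms: none
Why: Fluoride-driven cleavage of both silyl ethers in one operation; the pyridine buffer keeps the allylic lactone and the exocyclic methylene intact.

Step 13
Reactants: 19 lactone enone diol
Product: 20 (6S,7S,8R)-allylic bromide (bromine on C2 and Z-C10=C1)
Conditions: CBr4, PPh3, CH2Cl2, −20 °C
Reagents that add atoms: carbon tetrabromide, BrC(Br)(Br)Br
Why: Appel reaction on the primary allylic alcohol; the tertiary hydroxyl next to the ketone is too hindered and too deactivated to react. The bromide is used at once because the C8 hydroxyl could alkylate it on standing.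

Step 14
Reactants: 20 allylic bromide
Product: 21 (3S,6S,7S,8R)-3,8-dihydroxy-3,8-cyclogermacra-1(10),4,11(13)-trien-12,6-olide (cis-fused decalin-3,8-diol lactone)
Conditions: CrCl2, THF, rt, high dilution
Reagents that add atoms: none
Why: Intramolecular Nozaki–Hiyama (Barbier-type) allylation: two equivalents of divalent chromium insert into the C2–Br bond, and the allylchromium adds to the adjacent C3 ketone (held by the chromium alkoxide of the C8 hydroxyl) without touching the lactone or the conjugated alkenes. The γ-terminus C10 is fully substituted and could only close a cyclobutane, so the bond forms at C2 and the Z-alkene ends up inside cyclohexene ring B. C2 is tied to C8 through C9 and C10=C1 and can reach C3 only on the face that carries C9, so the ring fusion and the diol are cis (C3 becomes S).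

Step 15
Reactants: 21 cis-fused decalin-3,8-diol lactone
Product: 22 (6S,7S)-3,8-dioxogermacra-1(10)Z,4Z,11(13)-trien-12,6-olide (ten-membered 3,8-diketone)
Conditions: Pb(OAc)4, CH2Cl2, −20 °C, 15 min; filtered and used at once
Reagents that add atoms: none
Why: Criegee glycol cleavage: the two tertiary hydroxyls displace acetate on tetravalent lead to give a five-membered cyclic lead diester, which collapses in one two-electron fragmentation that breaks C3–C8, forms the C3 and C8 carbonyl groups and releases Pb(OAc)2 (divalent lead) and acetic acid. The closest known reaction is the cleavage of cis-9,10-decalindiols to cyclodecane-1,6-diones. No ring is closed by bond formation: the ten-membered ring appears because the bond shared by rings A and B is removed, so there is no macrocyclisation entropy to pay and no closure mode to control. No stereocentre is created; C3 and C8 are erased, C6 and C7 are untouched, and both Z double bonds come from six-membered rings in which no other geometry exists. The step needs a gauche O–C3–C8–O arrangement for the cyclic diester, which the cis ring fusion from step 14 provides, and chemoselectivity for the glycol over three alkenes, which Pb(OAc)4 shows at −20 °C. The product is a β-acyloxy ketone with an acidic C7 hydrogen and two β,γ-unsaturated ketones, so no base is added and it is reduced immediately, before C7 epimerisation, loss of the lactone carboxylate or transannular aldol closure can occur.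

Step 16
Reactants: 22 3,8-diketone
Product: 23 (6S,7R,8R)-8-hydroxy-3-oxogermacra-1(10)Z,4Z,11(13)-trien-12,6-olide
Conditions: NaBH4, MeOH/CH2Cl2, −78 °C; AcOH quench at −78 °C
Reagents that add atoms: none
Why: Without a cerium salt, borohydride reduces the saturated C8 ketone faster than the conjugated C3 ketone, and at −78 °C it does not add to the exocyclic methylene. In the Felkin–Anh arrangement the C7–C6 ring bond stands perpendicular to the carbonyl, hydride enters anti to it from the outer face with H7 over C9, and this gives 8R. The cold acidic quench keeps the new alkoxide from attacking the lactone.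

Step 17
Reactants: 23 8-hydroxy ketone
Product: 24 (1R,6S,7R,8R,10S)-1,10-epoxy-8-hydroxy-3-oxogermacra-4Z,11(13)-dien-12,6-olide
Conditions: VO(acac)2 (cat.), t-BuOOH, CH2Cl2, 0 °C
Reagents that add atoms: tert-butyl hydroperoxide, CC(C)(C)OO
Why: Hydroxyl-directed epoxidation of a homoallylic alcohol: the vanadate ester of O8 carries the peroxide to the C1=C10 alkene, while the enone alkene and the acrylate-type alkene are too electron-poor to react. Allylic strain with C2 holds C8 out of the alkene plane, and with C7 pointing outward the O8–vanadium unit can reach only one face, which gives the 1R,10S epoxide.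

Step 18
Reactants: 24 epoxy alcohol
Product: 25 (1R,6S,7R,8R,10S)-1,10-epoxy-8-(methacryloyloxy)-3-oxogermacra-4Z,11(13)-dien-12,6-olide
Conditions: methacrylic anhydride, Et3N, DMAP (cat.), CH2Cl2, 0 °C
Reagents that add atoms: methacrylic anhydride, CC(=C)C(=O)OC(=O)C(C)=C
Why: DMAP-catalysed acylation of the secondary alcohol with retention at C8; capping O8 now also stops it from attacking the lactone carbonyl or the epoxide later.

Step 19
Reactants: 25 methacrylate enone
Product: 26 (1R,3S,6S,7R,8R,10S)-1,10-epoxy-3-hydroxy-8-(methacryloyloxy)germacra-4Z,11(13)-dien-12,6-olide
Conditions: Zn(BH4)2, Et2O, −30 °C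
Reagents that add atoms: none
Why: Zinc borohydride reduces enones at the carbonyl and leaves esters, the lactone and the epoxide alone at this temperature. Zinc bridges the C3 carbonyl and the epoxide oxygen on C1 in a six-membered chelate (β-alkoxy ketone model), and external hydride then gives the 1,3-syn relation between the C1 and C3 oxygens, which is 3S.

Step 20
Reactants: 26 allylic alcohol
Product: 27 (1R,3S,4Z,6S,7R,8R,10S)-3-acetoxy-1,10-epoxy-8-(methacryloyloxy)germacra-4,11(13)-dien-12,6-olide (CNP0267696.1)
Conditions: Ac2O, pyridine, DMAP (cat.), CH2Cl2, 0 °C to rt
Reagents that add atoms: acetic anhydride, CC(=O)OC(C)=O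
Why: Nucleophilic-catalysed acetylation of the secondary allylic alcohol with retention at C3; nothing else in the molecule reacts with the anhydride.

## Compound list

1 | (S)-(+)-carvone | CC1=CC[C@@H](CC1=O)C(C)=C | starting material
2 | (5S)-5-(3-chloroprop-1-en-2-yl)-2-methylcyclohex-2-en-1-one | CC1=CC[C@@H](CC1=O)C(=C)CCl | intermediate
3 | 10-acetoxycarvone (acetate of 4) | CC1=CC[C@@H](CC1=O)C(=C)COC(C)=O | intermediate (not isolated)
4 | (5S)-5-(3-hydroxyprop-1-en-2-yl)-2-methylcyclohex-2-en-1-one | CC1=CC[C@@H](CC1=O)C(=C)CO | intermediate
5 | tert-butyldimethylsilyl ether of 4 | CC1=CC[C@@H](CC1=O)C(=C)CO[Si](C)(C)C(C)(C)C | intermediate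
6 | 2-[(tert-butyldiphenylsilyl)oxy]acetaldehyde | O=CCO[Si](c1ccccc1)(c1ccccc1)C(C)(C)C | starting material
7 | ethyl 2-[bis(2,2,2-trifluoroethoxy)phosphoryl]propanoate | CCOC(=O)C(C)P(=O)(OCC(F)(F)F)OCC(F)(F)F | starting material
8 | ethyl (Z)-4-[(tert-butyldiphenylsilyl)oxy]-2-methylbut-2-enoate | CCOC(=O)/C(C)=C\CO[Si](c1ccccc1)(c1ccccc1)C(C)(C)C | intermediate
9 | (Z)-4-[(tert-butyldiphenylsilyl)oxy]-2-methylbut-2-en-1-ol | OC/C(C)=C\CO[Si](c1ccccc1)(c1ccccc1)C(C)(C)C | intermediate
10 | [(Z)-4-bromo-3-methylbut-2-enoxy](tert-butyl)diphenylsilane | BrC/C(C)=C\CO[Si](c1ccccc1)(c1ccccc1)C(C)(C)C | intermediate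
11 | (7S,8R)-C8-alkylated ketone, side chain trans to the C7 substituent | CC1=CC[C@@H]([C@@H](C/C(C)=C\CO[Si](c2ccccc2)(c2ccccc2)C(C)(C)C)C1=O)C(=C)CO[Si](C)(C)C(C)(C)C | intermediate
12 | (7R,8R)-8-hydroxy ketone, hydroxyl trans to the C7 substituent | CC1=CC[C@@H]([C@](O)(C/C(C)=C\CO[Si](c2ccccc2)(c2ccccc2)C(C)(C)C)C1=O)C(=C)CO[Si](C)(C)C(C)(C)C | intermediate
13 | (7R,8R)-12-alcohol | CC1=CC[C@@H]([C@](O)(C/C(C)=C\CO[Si](c2ccccc2)(c2ccccc2)C(C)(C)C)C1=O)C(=C)CO | intermediate
14 | (7R,8R)-12-enal | CC1=CC[C@@H]([C@](O)(C/C(C)=C\CO[Si](c2ccccc2)(c2ccccc2)C(C)(C)C)C1=O)C(=C)C=O | intermediate (not isolated)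
15 | (7R,8R)-acrylic acid | CC1=CC[C@@H]([C@](O)(C/C(C)=C\CO[Si](c2ccccc2)(c2ccccc2)C(C)(C)C)C1=O)C(=C)C(O)=O | intermediate
16 | (7R,8R)-tris(trimethylsilyl) compound: C3 dienol ether, C8 ether, C12 silyl ester | C[Si](C)(C)OC1=C(C)C=C[C@@H]([C@]1(O[Si](C)(C)C)C/C(C)=C\CO[Si](c2ccccc2)(c2ccccc2)C(C)(C)C)C(=C)C(=O)O[Si](C)(C)C | intermediate (not isolated)
17 | (6R,7R,8R)-6-bromo enone, bromine trans to the C7 side chain | CC1=C[C@@H](Br)[C@@H]([C@](O[Si](C)(C)C)(C/C(C)=C\CO[Si](c2ccccc2)(c2ccccc2)C(C)(C)C)C1=O)C(=C)C(=O)O[Si](C)(C)C | intermediate (not isolated)
18 | (6S,7S,8R)-cis-lactone enone, O8 trimethylsilyl ether, C2 silyl ether | CC1=C[C@@H]2OC(=O)C(=C)[C@@H]2[C@](O[Si](C)(C)C)(C/C(C)=C\CO[Si](c3ccccc3)(c3ccccc3)C(C)(C)C)C1=O | intermediate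
19 | (6S,7S,8R)-cis-lactone enone diol | CC1=C[C@@H]2OC(=O)C(=C)[C@@H]2[C@](O)(C/C(C)=C\CO)C1=O | intermediate
20 | (6S,7S,8R)-cis-lactone enone, C2 allylic bromide | CC1=C[C@@H]2OC(=O)C(=C)[C@@H]2[C@](O)(C/C(C)=C\CBr)C1=O | intermediate
21 | (3S,6S,7S,8R)-3,8-dihydroxy-3,8-cyclogermacra-1(10),4,11(13)-trien-12,6-olide | O[C@]13CC(C)=CC[C@]3(O)C(C)=C[C@@H]2OC(=O)C(=C)[C@@H]21 | intermediate
22 | (6S,7S)-3,8-dioxogermacra-1(10)Z,4Z,11(13)-trien-12,6-olide | O=C1C/C(C)=C\CC(=O)/C(C)=C\[C@@H]2OC(=O)C(=C)[C@@H]21 | intermediate
23 | (6S,7R,8R)-8-hydroxy-3-oxogermacra-1(10)Z,4Z,11(13)-trien-12,6-olide | O[C@@H]1C/C(C)=C\CC(=O)/C(C)=C\[C@@H]2OC(=O)C(=C)[C@@H]21 | intermediate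
24 | (1R,6S,7R,8R,10S)-1,10-epoxy-8-hydroxy-3-oxogermacra-4Z,11(13)-dien-12,6-olide | O[C@@H]1C[C@]2(C)O[C@@H]2CC(=O)/C(C)=C\[C@@H]2OC(=O)C(=C)[C@@H]21 | intermediate
25 | (1R,6S,7R,8R,10S)-1,10-epoxy-8-(methacryloyloxy)-3-oxogermacra-4Z,11(13)-dien-12,6-olide | C=C(C)C(=O)O[C@@H]1C[C@]2(C)O[C@@H]2CC(=O)/C(C)=C\[C@@H]2OC(=O)C(=C)[C@@H]21 | intermediate
26 | (1R,3S,6S,7R,8R,10S)-1,10-epoxy-3-hydroxy-8-(methacryloyloxy)germacra-4Z,11(13)-dien-12,6-olide | C=C(C)C(=O)O[C@@H]1C[C@]2(C)O[C@@H]2C[C@H](O)/C(C)=C\[C@@H]2OC(=O)C(=C)[C@@H]21 | intermediate
27 | (1R,3S,4Z,6S,7R,8R,10S)-3-acetoxy-1,10-epoxy-8-(methacryloyloxy)germacra-4,11(13)-dien-12,6-olide | C=C(C)C(=O)O[C@@H]1C[C@]2(C)O[C@@H]2C[C@H](OC(C)=O)/C(C)=C\[C@@H]2OC(=O)C(=C)[C@@H]21 | target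

## Step count and risks

Total: 20 steps. Longest linear sequence: 17 steps (steps 1–3 and 7–20 from 1); the side-chain bromide 10 takes 3 steps (4–6).

Least certain steps:

1. Step 14 (ring B closure). The allylchromium must bond through its metal-bearing carbon, because the usual allyl-shifted pathway is closed. The most likely failure is that addition is slower than protonation or dimerisation of the allylmetal, or that the γ-acyloxy enone loses its carboxylate by reduction.

2. Step 15 (key step). Formation of the cyclic lead diester from a congested ditertiary diol may be slow, and the diketone may degrade on isolation through C7 epimerisation, loss of the lactone carboxylate or transannular aldol reaction.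
   - Fallback: it sets out from 21 and returns at 22. The same bond is cleaved by a one-electron pathway with (NH4)2Ce(NO3)6 in MeCN/H2O at 0 °C. This goes through an alkoxy radical, needs no cyclic diester and so also cleaves a diol that cannot reach the gauche arrangement. It makes no new compound (F0).

3. Step 11 (bromination and lactonisation). Bromine may attack C4 or the side-chain alkene instead of C6, or enter syn to the C7 side chain, which leads to elimination or a trans-fused lactone.
   - Fallback: it sets out from 15 and returns at 19, and forms the C6–O bond by iodolactonisation.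
   - The dienol ether 16 is hydrolysed under kinetic conditions (AcOH, THF/H2O, −78 °C) to the β,γ-unsaturated keto acid F1 (C5=C6).
   - I2 and NaHCO3 close the iodolactone F2; the 5-exo closure can only give the cis fusion.
   - Et3N eliminates hydrogen iodide through the C4 enolate to the conjugated lactone enone F3, and HF·pyridine gives 19.

4. Step 16 (C8 reduction). Hydride may attack from the other face if the ring does not adopt the Felkin–Anh arrangement; the enone or the exocyclic methylene may be reduced as well; and the new alkoxide may take over the lactone.
   - Fallback: it sets out from 22 and returns at 25. If the epimeric 8S alcohol F4 forms, Mitsunobu esterification with methacrylic acid (PPh3, diisopropyl azodicarboxylate) inverts C8 and installs the ester in one operation, giving the diene methacrylate F5.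
   - Reagent-controlled Shi epoxidation (fructose-derived ketone of the matching configuration, KHSO5) then gives 25.

5. Step 17 (epoxidation). Oxygen may be delivered to the wrong face if the vanadate ester reaches the alkene from a conformer other than the one assumed, and the Lewis-acidic metal may promote attack of O8 on the epoxide or the lactone.
   - Fallback: it sets out from 23 and returns at 24. Shi epoxidation with the chiral dioxirane selects the face by the configuration of the catalyst and attacks only the electron-rich trisubstituted alkene. It makes no new compound (F0).

6. Step 19 (C3 reduction). If the zinc chelate with the epoxide oxygen does not form in the ring, the facial selectivity may be poor, and some conjugate reduction is possible.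
   - Fallback: it sets out from 25 and returns at 27. The 3R alcohol F6 is inverted by Mitsunobu reaction with acetic acid (PPh3, diisopropyl azodicarboxylate), which gives the acetate 27 directly. Attack at the far end of the allylic system is the process to watch.

## Further compounds

F1 | step 11 | (7R,8R)-β,γ-unsaturated keto acid (C5=C6; C4 epimers) | CC1C=C[C@@H]([C@](O)(C/C(C)=C\CO[Si](c2ccccc2)(c2ccccc2)C(C)(C)C)C1=O)C(=C)C(O)=O
F2 | step 11 | (6R,7S,8R)-5-iodo cis-lactone, iodine trans to O6 (C4 epimers) | CC1[C@@H](I)[C@@H]2OC(=O)C(=C)[C@@H]2[C@](O)(C/C(C)=C\CO[Si](c3ccccc3)(c3ccccc3)C(C)(C)C)C1=O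
F3 | step 11 | (6S,7S,8R)-cis-lactone enone with free C8 hydroxyl and C2 silyl ether | CC1=C[C@@H]2OC(=O)C(=C)[C@@H]2[C@](O)(C/C(C)=C\CO[Si](c3ccccc3)(c3ccccc3)C(C)(C)C)C1=O
F4 | step 16 | (6S,7R,8S)-8-hydroxy-3-oxogermacra-1(10)Z,4Z,11(13)-trien-12,6-olide | O[C@H]1C/C(C)=C\CC(=O)/C(C)=C\[C@@H]2OC(=O)C(=C)[C@@H]21
F5 | step 16 | (6S,7R,8R)-8-(methacryloyloxy)-3-oxogermacra-1(10)Z,4Z,11(13)-trien-12,6-olide | C=C(C)C(=O)O[C@@H]1C/C(C)=C\CC(=O)/C(C)=C\[C@@H]2OC(=O)C(=C)[C@@H]21
F6 | step 19 | (1R,3R,6S,7R,8R,10S)-1,10-epoxy-3-hydroxy-8-(methacryloyloxy)germacra-4Z,11(13)-dien-12,6-olide | C=C(C)C(=O)O[C@@H]1C[C@]2(C)O[C@@H]2C[C@@H](O)/C(C)=C\[C@@H]2OC(=O)C(=C)[C@@H]21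
F0 | step 15 | none | none
F0 | step 17 | none | none
A1 | alternative 1 | seco S-ethyl thioester with C5 tributylstannyl alkene | CCSC(=O)[C@H](CC(=O)OC)[C@H](O[Si](C)(C)C(C)(C)C)C/C(C)=C\C[C@H](O[Si](CC)(CC)CC)/C(C)=C\[Sn](CCCC)(CCCC)CCCC
A2 | alternative 1 | ten-membered C6 ketone with the C7 acetate side chain | CC(C)(C)[Si](C)(C)O[C@@H]1C/C(C)=C\C[C@H](O[Si](CC)(CC)CC)/C(C)=C\C(=O)[C@@H]1CC(=O)OC
A3 | alternative 2 | eleven-membered α-chlorosulfone (sulfur between C1 and C10; C1 and C10 epimers) | CC(C)(C)[Si](C)(C)O[C@@H]1CC(C)S(=O)(=O)C(Cl)C[C@H](OCc2ccc(OC)cc2)/C(C)=C\[C@@H]2OC(=O)C[C@@H]21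
A4 | alternative 2 | ten-membered Z,Z-diene lactone | CC(C)(C)[Si](C)(C)O[C@@H]1C/C(C)=C\C[C@H](OCc2ccc(OC)cc2)/C(C)=C\[C@@H]2OC(=O)C[C@@H]21
A5 | alternative 3 | bicyclic lactol lactone with bis(trifluoroethyl) β-ketophosphonate chain (C4 and C5 epimers) | OC1O[C@H](C/C(C)=C\CC(=O)C(C)P(=O)(OCC(F)(F)F)OCC(F)(F)F)[C@H]2CC(=O)O[C@@H]12
A6 | alternative 3 | ten-membered Z-enone with free C8 hydroxyl | O[C@@H]1C/C(C)=C\CC(=O)/C(C)=C\[C@@H]2OC(=O)C[C@@H]21
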